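**Retrosynthetic overview** (carotenoid numbering)
1. The target is cut at C11=C12 and C11'=C12' (two Wittig reactions) into the commercial C10 trienedial and two C15 phosphonium salts: acetylenic for ring A, 7',8'-dihydro for ring B.
2. Ring A salt: C8–C9 Sonogashira bond to a ring alkyne. Ring B salt: C8'–C9' B-alkyl Suzuki bond to a ring vinyl compound. One (E)-3-iodobut-2-en-1-ol serves both and fixes 9E and 9'E.
3. Alkyne and vinyl compound both come from one aldehyde, the triethylsilyl (TES) ether of (4R)-4-hydroxy-β-cyclocitral.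
4. Its C4–O bond, which becomes both carbinol stereocentres (C3 and C3'), is made by a catalytic enantioselective 1,6-addition of triethylsilanol to safranal.
5. No ring is constructed: both cyclohexene rings come ready-made from safranal; ring B is joined to the chain first, ring A last.

Assumption: the facial sense of the new catalytic step must be fixed by experiment. The route is written for the amine pseudo-enantiomer that gives (4R)-5. The check is desilylation of a sample of the adduct and comparison with the aglycone of natural picrocrocin, which is the 4R alcohol.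

**Route**

Step 1
Reactants: 1 but-2-yn-1-ol
Product: 3 (2E)-3-iodobut-2-en-1-ol, via vinylzirconocene 2 (not isolated)
Conditions: i-Bu2AlH (1.0 equiv), THF, 0 °C; Cp2ZrCl2 + i-Bu2AlH (1.2 equiv each, gives Cp2Zr(H)Cl), 0 °C → rt; I2, −78 °C → rt; aq HCl
Reagents that add atoms: iodine, II
Why: Hydrozirconation–iodinolysis: syn Zr–H addition to the aluminium alkoxide puts zirconium on C3 (the carbon carrying the small methyl group), and C–Zr to C–I exchange with retention gives the E iodide that later fixes 9E and 9'E.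

Step 2
Reactants: 4 safranal (2,6,6-trimethylcyclohexa-1,3-diene-1-carbaldehyde)
Product: 5 (4R)-2,6,6-trimethyl-4-[(triethylsilyl)oxy]cyclohex-1-ene-1-carbaldehyde
Conditions: Et3SiOH (5 equiv), 9-amino-9-deoxy-epi-quinidine or 9-amino-9-deoxy-epi-quinine (20 mol %, the one that leads to the 4R series), PhCO2H (40 mol %), 4 Å MS, toluene (1 M), −20 °C; cold filtration through silica at full conversion
Reagents that add atoms: triethylsilanol, CC[Si](O)(CC)CC
Why: Proposed new method: the primary amine condenses with the hindered aldehyde to a vinylogous iminium ion; its β-carbon (ring C2) is fully substituted and blocked, so the silanol, hydrogen-bonded to and partly deprotonated by the quinuclidine nitrogen, adds at the δ-carbon (ring C4) on one enantiotopic face of the flat diene, which sets the 4R C–O stereocentre; γ-protonation of the dienamine at C3 and hydrolysis return the conjugated enal and the catalyst; low temperature, high concentration and excess silanol hold the reversible addition on the adduct side, and removing the amine at full conversion prevents retro-addition and loss of ee; closest known reaction types are the iminium-catalysed oxa-Michael addition of oximes to enals and the amine-catalysed 1,6-thia-Michael addition through vinylogous iminium ions.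

Step 3
Reactants: 5 (4R)-2,6,6-trimethyl-4-[(triethylsilyl)oxy]cyclohex-1-ene-1-carbaldehyde
Product: 6 triethyl{[(1R)-4-ethynyl-3,5,5-trimethylcyclohex-3-en-1-yl]oxy}silane
Conditions: TMSCHN2 (1.3 equiv), n-BuLi (1.25 equiv), THF, −78 °C; then 5, −78 °C → rt; aq NH4Cl
Reagents that add atoms: trimethylsilyldiazomethane, C[Si](C)(C)C=[N+]=[N-]
Why: Colvin homologation (addition of lithiated TMS-diazomethane, loss of silanolate and N2, 1,2-hydride shift of the alkylidene carbene) converts the hindered enal to the terminal enyne at low temperature, faster than γ-deprotonation, and leaves the silyl ether and the R centre untouched.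

Step 4
Reactants: 6 triethyl{[(1R)-4-ethynyl-3,5,5-trimethylcyclohex-3-en-1-yl]oxy}silane; 3 (2E)-3-iodobut-2-en-1-ol
Product: 7 (2E)-3-methyl-5-{(4R)-2,6,6-trimethyl-4-[(triethylsilyl)oxy]cyclohex-1-en-1-yl}pent-2-en-4-yn-1-ol
Conditions: PdCl2(PPh3)2 (3 mol %), CuI (6 mol %), Et3N, THF, rt, Ar
Reagents that add atoms: none
Why: Sonogashira coupling forms C8–C9 with retention of the iodide geometry (9E) and tolerates the free allylic alcohol and the silyl ether.

Step 5
Reactants: 7 (2E)-3-methyl-5-{(4R)-2,6,6-trimethyl-4-[(triethylsilyl)oxy]cyclohex-1-en-1-yl}pent-2-en-4-yn-1-ol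
Product: 9 {(2E)-5-[(4R)-4-hydroxy-2,6,6-trimethylcyclohex-1-en-1-yl]-3-methylpent-2-en-4-yn-1-yl}triphenylphosphonium bromide, via enyne diol 8 (not isolated)
Conditions: PPh3·HBr (1.2 equiv), MeOH, 0 °C → rt; crystallise (CH2Cl2/EtOAc)
Reagents that add atoms: triphenylphosphine hydrobromide, [Br-].c1ccc(cc1)[PH+](c1ccccc1)c1ccccc1
Why: Acidic methanol first removes the TES group, then the allylic alcohol is ionised and captured by PPh3 at the primary terminus (allylic phosphonium salt formation); the secondary homoallylic ring alcohol does not ionise.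

Step 6
Reactants: 5 (4R)-2,6,6-trimethyl-4-[(triethylsilyl)oxy]cyclohex-1-ene-1-carbaldehyde
Product: 10 triethyl{[(1R)-4-ethenyl-3,5,5-trimethylcyclohex-3-en-1-yl]oxy}silane
Conditions: Ph3PCH3Br (1.5 equiv), KN(SiMe3)2 (1.4 equiv), THF, 0 °C; then 5, 0 °C → rt
Reagents that add atoms: methyltriphenylphosphonium bromide, [Br-].C[P+](c1ccccc1)(c1ccccc1)c1ccccc1
Why: Wittig methylenation with the small unstabilised ylide works on β-cyclocitral-type aldehydes and creates no stereo element.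

Step 7
Reactants: 10 triethyl{[(1R)-4-ethenyl-3,5,5-trimethylcyclohex-3-en-1-yl]oxy}silane; 3 (2E)-3-iodobut-2-en-1-ol
Product: 12 (2E)-3-methyl-5-{(4R)-2,6,6-trimethyl-4-[(triethylsilyl)oxy]cyclohex-1-en-1-yl}pent-2-en-1-ol, via alkylborane 11 (not isolated)
Conditions: 9-BBN (1.3 equiv), THF, 0 °C → rt; then 3 M aq K3PO4, 3 (1.2 equiv), PdCl2(dppf) (5 mol %), AsPh3 (5 mol %), DMF, rt
Reagents that add atoms: none
Why: Hydroboration then B-alkyl Suzuki–Miyaura coupling: 9-BBN adds boron only to the terminal carbon of the twisted vinyl group (the tetrasubstituted ring olefin is inert), and coupling with retention of iodide geometry forms C8'–C9' with 9'E.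

Step 8
Reactants: 12 (2E)-3-methyl-5-{(4R)-2,6,6-trimethyl-4-[(triethylsilyl)oxy]cyclohex-1-en-1-yl}pent-2-en-1-ol
Product: 14 {(2E)-5-[(4R)-4-hydroxy-2,6,6-trimethylcyclohex-1-en-1-yl]-3-methylpent-2-en-1-yl}triphenylphosphonium bromide, via diol 13 (not isolated)
Conditions: PPh3·HBr (1.2 equiv), MeOH, 0 °C → rt; crystallise
Reagents that add atoms: triphenylphosphine hydrobromide, [Br-].c1ccc(cc1)[PH+](c1ccccc1)c1ccccc1
Why: As in step 5, TES methanolysis is followed by allylic phosphonium salt formation; PPh3 traps the E-configured allyl cation at the primary carbon before it can rotate or cyclise onto the ring olefin.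

Step 9
Reactants: 14 {(2E)-5-[(4R)-4-hydroxy-2,6,6-trimethylcyclohex-1-en-1-yl]-3-methylpent-2-en-1-yl}triphenylphosphonium bromide; 15 (2E,4E,6E)-2,7-dimethylocta-2,4,6-trienedial
Product: 18 (2E,4E,6E,8E,10E)-13-[(4R)-4-hydroxy-2,6,6-trimethylcyclohex-1-en-1-yl]-2,7,11-trimethyltrideca-2,4,6,8,10-pentaenal, via ylide 16 (not isolated), via 8Z-aldehyde 17 (not isolated)
Conditions: 15 (3 equiv), CH2Cl2/MeOH, 0 °C; 14 and NaOMe (1.1 equiv) added slowly, → rt; then heptane, 90 °C, Ar, dark; chromatography (excess 15 recovered)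
Reagents that add atoms: none
Why: Wittig olefination with the semi-stabilised allylic ylide forms C11'=C12'; excess dialdehyde and the lower electrophilicity of the more conjugated product keep it to one end, and heating converts the Z part of the new disubstituted bond to E.

Step 10
Reactants: 18 (2E,4E,6E,8E,10E)-13-[(4R)-4-hydroxy-2,6,6-trimethylcyclohex-1-en-1-yl]-2,7,11-trimethyltrideca-2,4,6,8,10-pentaenal; 9 {(2E)-5-[(4R)-4-hydroxy-2,6,6-trimethylcyclohex-1-en-1-yl]-3-methylpent-2-en-4-yn-1-yl}triphenylphosphonium bromide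
Product: 21 (all-E,3R,3'R)-7,8-didehydro-7',8'-dihydro-β,β-carotene-3,3'-diol (CNP0178054.1), via ylide 19 (not isolated), via 11Z-isomer 20 (not isolated)
Conditions: 9 (1.3 equiv), NaOMe (1.4 equiv), CH2Cl2/MeOH, 0 °C → rt; then EtOH, reflux, Ar, dark (no iodine); crystallise
Reagents that add atoms: none
Why: Wittig olefination of the apo-aldehyde with the acetylenic C15 ylide forms C11=C12 without protection of either hydroxyl; mild heating converts the 11Z part to 11E, while both carbinol centres and the 9E and 9'E bonds set earlier are not touched.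

**Compound list**
1 | but-2-yn-1-ol | CC#CCO | starting material
2 | (E)-[4-(diisobutylalumanyloxy)but-2-en-2-yl]zirconocene chloride | C/C(=C\CO[Al](CC(C)C)CC(C)C)[Zr](Cl)(C1C=CC=C1)C1C=CC=C1 | intermediate
3 | (2E)-3-iodobut-2-en-1-ol | C/C(I)=C\CO | intermediate
4 | safranal, 2,6,6-trimethylcyclohexa-1,3-diene-1-carbaldehyde | O=CC1=C(C)C=CCC1(C)C | starting material
5 | (4R)-2,6,6-trimethyl-4-[(triethylsilyl)oxy]cyclohex-1-ene-1-carbaldehyde | O=CC1=C(C)C[C@@H](O[Si](CC)(CC)CC)CC1(C)C | intermediate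
6 | triethyl{[(1R)-4-ethynyl-3,5,5-trimethylcyclohex-3-en-1-yl]oxy}silane | C#CC1=C(C)C[C@@H](O[Si](CC)(CC)CC)CC1(C)C | intermediate
7 | (2E)-3-methyl-5-{(4R)-2,6,6-trimethyl-4-[(triethylsilyl)oxy]cyclohex-1-en-1-yl}pent-2-en-4-yn-1-ol | OC/C=C(\C)C#CC1=C(C)C[C@@H](O[Si](CC)(CC)CC)CC1(C)C | intermediate
8 | (2E)-5-[(4R)-4-hydroxy-2,6,6-trimethylcyclohex-1-en-1-yl]-3-methylpent-2-en-4-yn-1-ol | OC/C=C(\C)C#CC1=C(C)C[C@@H](O)CC1(C)C | intermediate
9 | {(2E)-5-[(4R)-4-hydroxy-2,6,6-trimethylcyclohex-1-en-1-yl]-3-methylpent-2-en-4-yn-1-yl}triphenylphosphonium bromide | [Br-].c1ccccc1[P+](c1ccccc1)(c1ccccc1)C/C=C(\C)C#CC1=C(C)C[C@@H](O)CC1(C)C | intermediate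
10 | triethyl{[(1R)-4-ethenyl-3,5,5-trimethylcyclohex-3-en-1-yl]oxy}silane | C=CC1=C(C)C[C@@H](O[Si](CC)(CC)CC)CC1(C)C | intermediate
11 | 9-(2-{(4R)-2,6,6-trimethyl-4-[(triethylsilyl)oxy]cyclohex-1-en-1-yl}ethyl)-9-borabicyclo[3.3.1]nonane | C1CCC2CCCC1B2CCC1=C(C)C[C@@H](O[Si](CC)(CC)CC)CC1(C)C | intermediate
12 | (2E)-3-methyl-5-{(4R)-2,6,6-trimethyl-4-[(triethylsilyl)oxy]cyclohex-1-en-1-yl}pent-2-en-1-ol | OC/C=C(\C)CCC1=C(C)C[C@@H](O[Si](CC)(CC)CC)CC1(C)C | intermediate
13 | (2E)-5-[(4R)-4-hydroxy-2,6,6-trimethylcyclohex-1-en-1-yl]-3-methylpent-2-en-1-ol | OC/C=C(\C)CCC1=C(C)C[C@@H](O)CC1(C)C | intermediate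
14 | {(2E)-5-[(4R)-4-hydroxy-2,6,6-trimethylcyclohex-1-en-1-yl]-3-methylpent-2-en-1-yl}triphenylphosphonium bromide | [Br-].c1ccccc1[P+](c1ccccc1)(c1ccccc1)C/C=C(\C)CCC1=C(C)C[C@@H](O)CC1(C)C | intermediate
15 | (2E,4E,6E)-2,7-dimethylocta-2,4,6-trienedial | O=C/C(C)=C/C=C/C=C(C)/C=O | starting material
16 | {(2E)-5-[(4R)-4-hydroxy-2,6,6-trimethylcyclohex-1-en-1-yl]-3-methylpent-2-en-1-ylidene}triphenylphosphorane | c1ccccc1P(c1ccccc1)(c1ccccc1)=C/C=C(\C)CCC1=C(C)C[C@@H](O)CC1(C)C | intermediate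
17 | (2E,4E,6E,8Z,10E)-13-[(4R)-4-hydroxy-2,6,6-trimethylcyclohex-1-en-1-yl]-2,7,11-trimethyltrideca-2,4,6,8,10-pentaenal | O=C/C(C)=C/C=C/C=C(C)/C=C\C=C(/C)CCC1=C(C)C[C@@H](O)CC1(C)C | intermediate
18 | (2E,4E,6E,8E,10E)-13-[(4R)-4-hydroxy-2,6,6-trimethylcyclohex-1-en-1-yl]-2,7,11-trimethyltrideca-2,4,6,8,10-pentaenal | O=C/C(C)=C/C=C/C=C(C)/C=C/C=C(\C)CCC1=C(C)C[C@@H](O)CC1(C)C | intermediate
19 | {(2E)-5-[(4R)-4-hydroxy-2,6,6-trimethylcyclohex-1-en-1-yl]-3-methylpent-2-en-4-yn-1-ylidene}triphenylphosphorane | c1ccccc1P(c1ccccc1)(c1ccccc1)=C/C=C(\C)C#CC1=C(C)C[C@@H](O)CC1(C)C | intermediate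
20 | (11Z,3R,3'R)-7,8-didehydro-7',8'-dihydro-β,β-carotene-3,3'-diol | CC1=C(C#C/C(C)=C/C=C\C(C)=C\C=C\C=C(C)\C=C\C=C(/C)CCC2=C(C)C[C@@H](O)CC2(C)C)C(C)(C)C[C@H](O)C1 | intermediate
21 | (all-E,3R,3'R)-7,8-didehydro-7',8'-dihydro-β,β-carotene-3,3'-diol | CC1=C(C#C/C(C)=C/C=C/C(C)=C/C=C/C=C(C)/C=C/C=C(\C)CCC2=C(C)C[C@@H](O)CC2(C)C)C(C)(C)C[C@H](O)C1 | target

**Step count and risks**
Total steps: 10. Longest linear sequence: 6 (steps 2, 6, 7, 8, 9, 10).

Three steps most likely to fail:

1. Step 2, the proposed new step. The hindered aldehyde may form the iminium ion slowly, the silanol is a weak nucleophile, and the addition is reversible, so conversion may stall or the ee may erode. The fallback uses known chemistry and runs from 4 back to 5. Jacobsen–Katsuki epoxidation of the cis-disubstituted C3=C4 bond of 4 uses the (salen)MnCl catalyst N,N'-bis(3,5-di-tert-butylsalicylidene)cyclohexane-1,2-diaminomanganese chloride with buffered NaOCl and 4-phenylpyridine N-oxide in CH2Cl2 at 0 °C, the catalyst enantiomer being chosen by the rotation of the next compound. It gives (1R,6S)-2,4,4-trimethyl-7-oxabicyclo[4.1.0]hept-2-ene-3-carbaldehyde F1. Palladium-catalysed formate hydrogenolysis of this alkenyl oxirane (Pd2(dba)3, n-Bu3P, HCO2H/Et3N, dioxane, rt) cleaves only the allylic C–O bond and keeps the enal conjugated. It gives (4R)-4-hydroxy-2,6,6-trimethylcyclohex-1-ene-1-carbaldehyde F2, the picrocrocin aglycone. Et3SiCl and imidazole in DMF then give 5.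

2. Step 7. The neopentyl-like alkylborane may transmetalate slowly, and protodeboronation or β-hydride elimination would cost material. The fallback runs from 10 to 12 and builds the trisubstituted olefin by carbometalation instead of cross-coupling. Borane 11 is oxidised (NaBO3·4H2O, THF/H2O) to 2-{(4R)-2,6,6-trimethyl-4-[(triethylsilyl)oxy]cyclohex-1-en-1-yl}ethan-1-ol F3. I2, PPh3 and imidazole give triethyl{[(1R)-4-(2-iodoethyl)-3,5,5-trimethylcyclohex-3-en-1-yl]oxy}silane F4. LiC≡CH·H2NCH2CH2NH2 in DMSO gives {[(1R)-4-(but-3-yn-1-yl)-3,5,5-trimethylcyclohex-3-en-1-yl]oxy}triethylsilane F5. Negishi methylalumination (Me3Al, Cp2ZrCl2 cat., CH2Cl2), then n-BuLi and paraformaldehyde, gives 12; the E geometry follows from syn carbometalation.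

3. Step 10. The Wittig reaction gives Z isomers at the new bond, acetylenic carotenoids drift towards 9Z on long heating, and the polyene is sensitive to air and light, so all-E material may be hard to obtain pure. The fallback runs from 7 to 21 and uses an E-selective Horner–Wadsworth–Emmons reaction. PBr3 (cat. pyridine, Et2O, −20 °C) gives {[(1R)-4-[(3E)-5-bromo-3-methylpent-3-en-1-yn-1-yl]-3,5,5-trimethylcyclohex-3-en-1-yl]oxy}triethylsilane F6. Arbuzov reaction with P(OEt)3 gives diethyl [(2E)-3-methyl-5-{(4R)-2,6,6-trimethyl-4-[(triethylsilyl)oxy]cyclohex-1-en-1-yl}pent-2-en-4-yn-1-yl]phosphonate F7. Its anion (NaN(SiMe3)2, 2.2 equiv, THF, −78 °C → rt) reacts with aldehyde 18 to give (all-E,3R,3'R)-3-(triethylsilyloxy)-7,8-didehydro-7',8'-dihydro-β,β-caroten-3'-ol F8. Bu4NF buffered with AcOH in THF then gives 21.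

**Further compounds**
F1 | step 2 | (1R,6S)-2,4,4-trimethyl-7-oxabicyclo[4.1.0]hept-2-ene-3-carbaldehyde | O=CC1=C(C)[C@H]2O[C@H]2CC1(C)C
F2 | step 2 | (4R)-4-hydroxy-2,6,6-trimethylcyclohex-1-ene-1-carbaldehyde | O=CC1=C(C)C[C@@H](O)CC1(C)C
F3 | step 7 | 2-{(4R)-2,6,6-trimethyl-4-[(triethylsilyl)oxy]cyclohex-1-en-1-yl}ethan-1-ol | OCCC1=C(C)C[C@@H](O[Si](CC)(CC)CC)CC1(C)C
F4 | step 7 | triethyl{[(1R)-4-(2-iodoethyl)-3,5,5-trimethylcyclohex-3-en-1-yl]oxy}silane | ICCC1=C(C)C[C@@H](O[Si](CC)(CC)CC)CC1(C)C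
F5 | step 7 | {[(1R)-4-(but-3-yn-1-yl)-3,5,5-trimethylcyclohex-3-en-1-yl]oxy}triethylsilane | C#CCCC1=C(C)C[C@@H](O[Si](CC)(CC)CC)CC1(C)C
F6 | step 10 | {[(1R)-4-[(3E)-5-bromo-3-methylpent-3-en-1-yn-1-yl]-3,5,5-trimethylcyclohex-3-en-1-yl]oxy}triethylsilane | BrC/C=C(\C)C#CC1=C(C)C[C@@H](O[Si](CC)(CC)CC)CC1(C)C
F7 | step 10 | diethyl [(2E)-3-methyl-5-{(4R)-2,6,6-trimethyl-4-[(triethylsilyl)oxy]cyclohex-1-en-1-yl}pent-2-en-4-yn-1-yl]phosphonate | CCOP(=O)(OCC)C/C=C(\C)C#CC1=C(C)C[C@@H](O[Si](CC)(CC)CC)CC1(C)C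
F8 | step 10 | (all-E,3R,3'R)-3-(triethylsilyloxy)-7,8-didehydro-7',8'-dihydro-β,β-caroten-3'-ol | CC1=C(C#C/C(C)=C/C=C/C(C)=C/C=C/C=C(C)/C=C/C=C(\C)CCC2=C(C)C[C@@H](O)CC2(C)C)C(C)(C)C[C@H](O[Si](CC)(CC)CC)C1
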